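## Retrosynthetic overview

1. Feature: ring B is a benzene with oxygen only at C2' and C5' (para to each other), one carbon substituent (chromone C2) at C1' next to the C2' oxygen, and hydrogen at C3', C4' and C6'. An alkenyl alkoxy carbene, one CO and a terminal alkyne give exactly this pattern in one benzannulation.
2. Endgame: target ⇐ BCl3 cleavage of 3-OBn and the peri 5-OMe ⇐ hydroquinone ⇐ quinone ⇐ 2'-hydroxy-5'-methoxyphenyl flavone. The 5'-OMe is exchanged for OH by oxidation and then reduction.
3. Key disconnection: ring B ⇒ 3-benzyloxy-2-ethynyl-5,6,7,8-tetramethoxychromone + Cr(CO)5[C(OMe)CH=CHSiMe3], cutting C5'–C6', C1'–C2' and C2'–C3'. Silicon serves as a traceless stabiliser of the vinyl carbene.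
4. Ethynyl ⇐ C2 aldehyde ⇐ C2 ester. Ring C ⇐ oxalate Claisen condensation and cyclodehydration of an aryl benzyloxymethyl ketone. That ketone comes from ortho-lithiation of MOM-protected 2,3,4,5-tetramethoxyphenol and a Weinreb amide.
5. Ring order: A (bought as 1,2,3,4-tetramethoxybenzene), then C (step 5), then B (step 10).

Key step: step 10

Remark on the carbene partner: the unsubstituted complex Cr(CO)5[C(OMe)CH=CH2] is a very strong Michael acceptor and is expected to polymerise at the temperature at which CO dissociates. Its (E)-β-trimethylsilyl derivative is therefore used; the same three bonds form, and silicon leaves by a carbon-to-oxygen shift followed by hydrolysis.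
Remark on the aryl ketone: a Lewis-acid Fries or Friedel–Crafts acylation would endanger the benzyl ether and the ortho methyl ethers, so the ketone is made by anionic chemistry.
Remark on stereochemistry: the target has no stereocentre. The E-alkene of the silylvinyl fragment is the only stereo-element of the route, and it disappears on aromatisation.

## Route

Step 1
Reactants: 1 1,2,3,4-tetramethoxybenzene
Product: 4 2,3,4,5-tetramethoxyphenol, via 2,3,4,5-tetramethoxyphenyllithium 2 (not isolated), via dimethyl arylboronate 3 (not isolated)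
Conditions: n-BuLi, TMEDA, THF, 0 °C; B(OMe)3, −78 °C → rt; AcOH, 30% aq H2O2, 0 °C → rt
Reagents that add atoms: hydrogen peroxide, OO (phenol oxygen of 4); trimethyl borate, COB(OC)OC (B(OMe)2 of 3); n-butyllithium, [Li]CCCC (Li of 2)
Why: Directed ortho-lithiation next to OMe (the two ring hydrogens of 1 are equivalent), borate trapping and the peroxide-induced 1,2-aryl shift from boron to oxygen form a standard arene-to-phenol sequence, and the cold, acetic acid-buffered oxidation keeps the electron-rich phenol from going on to a quinone.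

Step 2
Reactants: 4 2,3,4,5-tetramethoxyphenol
Product: 5 1,2,3,4-tetramethoxy-5-(methoxymethoxy)benzene
Conditions: MOMCl, i-Pr2NEt, CH2Cl2, 0 °C → rt
Reagents that add atoms: chloromethyl methyl ether, COCCl
Why: O-Alkylation of the phenol by the reactive α-chloro ether (acetal protection) masks the acidic OH and installs a strong directing group for the next lithiation.

Step 3
Reactants: 6 benzyloxyacetyl chloride
Product: 7 2-(benzyloxy)-N-methoxy-N-methylacetamide
Conditions: MeNH(OMe)·HCl, Et3N, CH2Cl2, 0 °C → rt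
Reagents that add atoms: N,O-dimethylhydroxylamine hydrochloride, CNOC.Cl
Why: N-Acylation of N,O-dimethylhydroxylamine by an acid chloride (Weinreb amide formation) is fast at 0 °C and leaves the benzyl ether untouched.

Step 4
Reactants: 5 1,2,3,4-tetramethoxy-5-(methoxymethoxy)benzene; 7 2-(benzyloxy)-N-methoxy-N-methylacetamide
Product: 9 2-(benzyloxy)-1-[2-(methoxymethoxy)-3,4,5,6-tetramethoxyphenyl]ethan-1-one, via aryllithium 8 (not isolated)
Conditions: n-BuLi, THF, 0 °C; then 7, −78 → 0 °C; aq NH4Cl
Reagents that add atoms: n-butyllithium, [Li]CCCC (Li of 8 only)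
Why: Directed ortho-metalation followed by Weinreb ketone synthesis: the only ring hydrogen of 5 lies between OMOM and OMe and is removed cleanly, the chelated tetrahedral adduct stops at the ketone, and the base-only conditions spare the benzyl and methyl ethers.

Step 5
Reactants: 9 2-(benzyloxy)-1-[2-(methoxymethoxy)-3,4,5,6-tetramethoxyphenyl]ethan-1-one
Product: 11 ethyl 3-(benzyloxy)-5,6,7,8-tetramethoxy-4-oxo-4H-chromene-2-carboxylate, via diketo ester 10 (not isolated)
Conditions: (CO2Et)2, NaOEt, EtOH–THF, rt → 50 °C; then conc. HCl, EtOH, reflux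
Reagents that add atoms: diethyl oxalate, CCOC(=O)C(=O)OCC
Why: Crossed Claisen condensation of the benzyloxymethyl ketone enolate with the non-enolisable, doubly activated oxalate is driven by deprotonation of the still acidic 10, after which HCl removes the MOM group and the freed phenol adds to the α-keto ester carbonyl and loses water (6-exo-trig closure of ring C, the classical chromone-2-carboxylate synthesis, also the bond set used for 3-benzyloxy-4-pyranone-2-carboxylates).

Step 6
Reactants: 11 ethyl 3-(benzyloxy)-5,6,7,8-tetramethoxy-4-oxo-4H-chromene-2-carboxylate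
Product: 12 3-(benzyloxy)-2-(hydroxymethyl)-5,6,7,8-tetramethoxy-4H-chromen-4-one
Conditions: NaBH4, MeOH–THF, 0 °C
Reagents that add atoms: none
Why: Chemoselective borohydride reduction: the C2 ester is activated by the ring oxygen and the electron-poor pyranone and reacts at 0 °C, whereas C4=O is a vinylogous ester flanked by 3-OBn and 5-OMe and stays intact, as is known for chromone-2-carboxylates.

Step 7
Reactants: 12 3-(benzyloxy)-2-(hydroxymethyl)-5,6,7,8-tetramethoxy-4H-chromen-4-one
Product: 13 3-(benzyloxy)-5,6,7,8-tetramethoxy-4-oxo-4H-chromene-2-carbaldehyde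
Conditions: Dess–Martin periodinane, CH2Cl2, 0 °C → rt
Reagents that add atoms: none
Why: Dess–Martin oxidation converts the primary, allylic-type alcohol into the aldehyde under neutral, anhydrous conditions without over-oxidation and without touching the ethers or the pyranone.

Step 8
Reactants: 13 3-(benzyloxy)-5,6,7,8-tetramethoxy-4-oxo-4H-chromene-2-carbaldehyde
Product: 14 3-(benzyloxy)-2-ethynyl-5,6,7,8-tetramethoxy-4H-chromen-4-one
Conditions: Me3SiCHN2, LiN(i-Pr)2, THF, −78 °C; then 13, −78 → 0 °C; aq NH4Cl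
Reagents that add atoms: trimethylsilyldiazomethane, C[Si](C)(C)C=[N+]=[N-] (the terminal alkyne carbon)
Why: Colvin rearrangement: the lithiated silyl diazomethane adds at −78 °C to the aldehyde, by far the most electrophilic carbonyl of 13, Peterson-type loss of lithium trimethylsilanolate gives a diazoalkene, and loss of N2 with a 1,2-shift in the alkylidene carbene gives the terminal alkyne in an aprotic medium, so no alcohol is present to add to the pyranone or to the conjugated alkyne.

Step 9
Reactants: 15 (E)-(2-bromovinyl)trimethylsilane; 16 chromium hexacarbonyl, Cr(CO)6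
Product: 19 pentacarbonyl[(2E)-1-methoxy-3-(trimethylsilyl)prop-2-en-1-ylidene]chromium, via (E)-2-(trimethylsilyl)vinyllithium 17 (not isolated), via lithium acylchromate 18 (not isolated)
Conditions: t-BuLi (2 equiv), Et2O, −78 °C; Cr(CO)6, Et2O, −78 °C → rt; solvent change, Me3OBF4, CH2Cl2, 0 °C
Reagents that add atoms: trimethyloxonium tetrafluoroborate, C[O+](C)C.F[B-](F)(F)F (O-methyl of 19); tert-butyllithium, [Li]C(C)(C)C (Li of 17 and 18)
Why: Fischer carbene synthesis: bromine–lithium exchange with retention of the E geometry, addition of the vinyllithium to a CO ligand of Cr(CO)6 and O-methylation of the acylate by the hard oxonium salt give the alkoxy carbene complex of zerovalent chromium, whose β-silyl group shields the Michael-acceptor terminus.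

Step 10
Reactants: 14 3-(benzyloxy)-2-ethynyl-5,6,7,8-tetramethoxy-4H-chromen-4-one; 19 pentacarbonyl[(2E)-1-methoxy-3-(trimethylsilyl)prop-2-en-1-ylidene]chromium
Product: 22 3-(benzyloxy)-2-(2-hydroxy-5-methoxyphenyl)-5,6,7,8-tetramethoxy-4H-chromen-4-one, via Cr(CO)3-bound aryl silyl ether 20 (not isolated), via aryl trimethylsilyl ether 21 (not isolated)
Conditions: 19 (1.5 equiv), THF (0.1 M), 55 °C, Ar; then air, Et2O, rt; then 1 M HCl, THF, rt
Reagents that add atoms: none
Why: Thermal loss of one CO from 19 opens a site for the terminal alkyne of 14, which inserts into the Cr=C bond to give a vinylcarbene, and migration of a CO ligand then gives a chromium-bound dienylketene (Dötz benzannulation of an alkenyl alkoxy carbene complex with a terminal alkyne, a well-established reaction type). Ring B closes by 6π electrocyclisation of that ketene onto the silylvinyl terminus, so the three new bonds are C5'–C6' (carbene carbon to alkyne CH), C1'–C2' (substituted alkyne carbon to CO carbon) and C2'–C3' (CO carbon to vinyl β-carbon). The resulting cyclohexa-2,4-dienone carries H and SiMe3 on C3' and aromatises by a 1,3-shift of silicon to the neighbouring oxygen, the known behaviour of β-silylvinyl complexes, which makes 19 a stable stand-in for the parent vinyl complex. No stereocentre is formed. The step needs regioselective insertion, and the steric difference between H and the 3-benzyloxychromon-2-yl group places the large group next to the CO-derived carbon, which puts the oxygen from CO at C2' and the methoxy group at C5'. Air removes the Cr(CO)3 fragment without touching the 5,8-dimethoxy pair of ring A, which (NH4)2Ce(NO3)6 would attack, and dilute acid cleaves the labile aryl O–SiMe3 bond.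

Step 11
Reactants: 22 3-(benzyloxy)-2-(2-hydroxy-5-methoxyphenyl)-5,6,7,8-tetramethoxy-4H-chromen-4-one
Product: 23 2-[3-(benzyloxy)-5,6,7,8-tetramethoxy-4-oxo-4H-chromen-2-yl]cyclohexa-2,5-diene-1,4-dione
Conditions: PhI(OAc)2, MeCN–H2O, 0 °C
Reagents that add atoms: water, O (the C5' carbonyl oxygen)
Why: Hypervalent-iodine oxidative demethylation of a 4-methoxyphenol: ligand exchange at the free 2'-OH, attack of water at C5' and loss of methanol give the para-quinone, and because PhI(OAc)2 needs a free phenol the fully etherified ring A is left alone.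

Step 12
Reactants: 23 2-[3-(benzyloxy)-5,6,7,8-tetramethoxy-4-oxo-4H-chromen-2-yl]cyclohexa-2,5-diene-1,4-dione
Product: 24 3-(benzyloxy)-2-(2,5-dihydroxyphenyl)-5,6,7,8-tetramethoxy-4H-chromen-4-one
Conditions: Na2S2O4, EtOAc–H2O, rt
Reagents that add atoms: none
Why: Two-electron reduction of a 1,4-benzoquinone by dithionite in a two-phase system is a mild standard reaction that affects neither the pyranone nor the benzyl ether.

Step 13
Reactants: 24 3-(benzyloxy)-2-(2,5-dihydroxyphenyl)-5,6,7,8-tetramethoxy-4H-chromen-4-one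
Product: 25 2-(2,5-dihydroxyphenyl)-3,5-dihydroxy-6,7,8-trimethoxy-4H-chromen-4-one (target)
Conditions: BCl3 (excess), C6HMe5, CH2Cl2, −78 → 0 °C; then MeOH, dilute aq HCl
Reagents that add atoms: none
Why: Lewis-acid ether cleavage: BCl3 ionises the benzyl ether at low temperature with pentamethylbenzene as a non-basic trap for the benzyl cation, and on warming the boron held at C4=O directs demethylation to the peri 5-OMe through a six-membered chelate, the known selectivity for 5-methoxyflavones, while the 6-, 7- and 8-OMe groups lack this assistance.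

## Compound list

1 | 1,2,3,4-tetramethoxybenzene | COc1ccc(OC)c(OC)c1OC | starting material
2 | 2,3,4,5-tetramethoxyphenyllithium | [Li]c1cc(OC)c(OC)c(OC)c1OC | intermediate (not isolated)
3 | dimethyl (2,3,4,5-tetramethoxyphenyl)boronate | COB(OC)c1cc(OC)c(OC)c(OC)c1OC | intermediate (not isolated)
4 | 2,3,4,5-tetramethoxyphenol | Oc1cc(OC)c(OC)c(OC)c1OC | intermediate
5 | 1,2,3,4-tetramethoxy-5-(methoxymethoxy)benzene | COCOc1cc(OC)c(OC)c(OC)c1OC | intermediate
6 | benzyloxyacetyl chloride | O=C(Cl)COCc1ccccc1 | starting material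
7 | 2-(benzyloxy)-N-methoxy-N-methylacetamide | CON(C)C(=O)COCc1ccccc1 | intermediate
8 | 2-(methoxymethoxy)-3,4,5,6-tetramethoxyphenyllithium | [Li]c1c(OCOC)c(OC)c(OC)c(OC)c1OC | intermediate (not isolated)
9 | 2-(benzyloxy)-1-[2-(methoxymethoxy)-3,4,5,6-tetramethoxyphenyl]ethan-1-one | COCOc1c(OC)c(OC)c(OC)c(OC)c1C(=O)COCc1ccccc1 | intermediate
10 | ethyl 3-(benzyloxy)-4-[2-(methoxymethoxy)-3,4,5,6-tetramethoxyphenyl]-2,4-dioxobutanoate (racemic, enolisable at C3; this centre is lost on ring closure) | CCOC(=O)C(=O)C(OCc1ccccc1)C(=O)c1c(OCOC)c(OC)c(OC)c(OC)c1OC | intermediate (not isolated)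
11 | ethyl 3-(benzyloxy)-5,6,7,8-tetramethoxy-4-oxo-4H-chromene-2-carboxylate | COc1c(OC)c(OC)c2c(=O)c(OCc3ccccc3)c(C(=O)OCC)oc2c1OC | intermediate
12 | 3-(benzyloxy)-2-(hydroxymethyl)-5,6,7,8-tetramethoxy-4H-chromen-4-one | COc1c(OC)c(OC)c2c(=O)c(OCc3ccccc3)c(CO)oc2c1OC | intermediate
13 | 3-(benzyloxy)-5,6,7,8-tetramethoxy-4-oxo-4H-chromene-2-carbaldehyde | COc1c(OC)c(OC)c2c(=O)c(OCc3ccccc3)c(C=O)oc2c1OC | intermediate
14 | 3-(benzyloxy)-2-ethynyl-5,6,7,8-tetramethoxy-4H-chromen-4-one | COc1c(OC)c(OC)c2c(=O)c(OCc3ccccc3)c(C#C)oc2c1OC | intermediate (key-step precursor)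
15 | (E)-(2-bromovinyl)trimethylsilane | C[Si](C)(C)/C=C/Br | starting material
16 | chromium hexacarbonyl, Cr(CO)6 | O=C=[Cr](=C=O)(=C=O)(=C=O)(=C=O)=C=O | starting material
17 | (E)-2-(trimethylsilyl)vinyllithium | [Li]/C=C/[Si](C)(C)C | intermediate (not isolated)
18 | lithium pentacarbonyl[(2E)-1-oxido-3-(trimethylsilyl)prop-2-en-1-ylidene]chromate | [Li+].[O-]C(/C=C/[Si](C)(C)C)=[Cr](=C=O)(=C=O)(=C=O)(=C=O)=C=O | intermediate (not isolated)
19 | pentacarbonyl[(2E)-1-methoxy-3-(trimethylsilyl)prop-2-en-1-ylidene]chromium, Cr(CO)5[C(OMe)CH=CHSiMe3], zerovalent chromium | COC(/C=C/[Si](C)(C)C)=[Cr](=C=O)(=C=O)(=C=O)(=C=O)=C=O | intermediate (key-step precursor)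
20 | tricarbonylchromium complex of 21, Cr(CO)3 bound η6 to ring B (metal fragment written as a separate part) | COc1c(OC)c(OC)c2c(=O)c(OCc3ccccc3)c(-c3cc(OC)ccc3O[Si](C)(C)C)oc2c1OC.[Cr](=C=O)(=C=O)=C=O | intermediate (not isolated)
21 | 3-(benzyloxy)-5,6,7,8-tetramethoxy-2-{5-methoxy-2-[(trimethylsilyl)oxy]phenyl}-4H-chromen-4-one | COc1c(OC)c(OC)c2c(=O)c(OCc3ccccc3)c(-c3cc(OC)ccc3O[Si](C)(C)C)oc2c1OC | intermediate (not isolated)
22 | 3-(benzyloxy)-2-(2-hydroxy-5-methoxyphenyl)-5,6,7,8-tetramethoxy-4H-chromen-4-one | COc1c(OC)c(OC)c2c(=O)c(OCc3ccccc3)c(-c3cc(OC)ccc3O)oc2c1OC | intermediate (key-step product)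
23 | 2-[3-(benzyloxy)-5,6,7,8-tetramethoxy-4-oxo-4H-chromen-2-yl]cyclohexa-2,5-diene-1,4-dione | COc1c(OC)c(OC)c2c(=O)c(OCc3ccccc3)c(C3=CC(=O)C=CC3=O)oc2c1OC | intermediate
24 | 3-(benzyloxy)-2-(2,5-dihydroxyphenyl)-5,6,7,8-tetramethoxy-4H-chromen-4-one | COc1c(OC)c(OC)c2c(=O)c(OCc3ccccc3)c(-c3cc(O)ccc3O)oc2c1OC | intermediate
25 | 2-(2,5-dihydroxyphenyl)-3,5-dihydroxy-6,7,8-trimethoxy-4H-chromen-4-one | COc1c(OC)c(O)c2c(=O)c(O)c(-c3cc(O)ccc3O)oc2c1OC | target

## Step count and risk

Total steps: 13. Longest linear sequence: 11 steps (1, 2, 4, 5, 6, 7, 8, 10, 11, 12, 13). Steps 3 and 9 are side branches.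

**Step 10.**
- Risk: alkyne insertion may be sluggish, because the triple bond is conjugated with the electron-poor pyranone and is crowded by the 3-benzyloxy group. Thermal decay of the carbene complex, uptake of a second alkyne, or an incomplete carbon-to-oxygen silyl shift could then take over.
- Fallback: ring B is brought in ready-made by a Baker–Venkataraman flavone synthesis, setting out from 9.
- Methanolic HCl removes the MOM group and gives 2-(benzyloxy)-1-(2-hydroxy-3,4,5,6-tetramethoxyphenyl)ethan-1-one F1.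
- Esterification with commercial 2,5-bis(benzyloxy)benzoic acid (EDC·HCl, DMAP, CH2Cl2) gives 2-[(benzyloxy)acetyl]-3,4,5,6-tetramethoxyphenyl 2,5-bis(benzyloxy)benzoate F2.
- LiN(SiMe3)2 in THF moves the aroyl group from oxygen to the α-carbon and gives 2-(benzyloxy)-1-[2,5-bis(benzyloxy)phenyl]-3-(2-hydroxy-3,4,5,6-tetramethoxyphenyl)propane-1,3-dione F3.
- AcOH with catalytic H2SO4 closes ring C to 3-(benzyloxy)-2-[2,5-bis(benzyloxy)phenyl]-5,6,7,8-tetramethoxy-4H-chromen-4-one F4.
- BCl3 and pentamethylbenzene, as in step 13, remove the three benzyl groups and the 5-methyl ether, and the route is rejoined at 25.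

**Step 8.**
- Risk: the lithiated diazo reagent or the lithium silanolate may attack C2 of the pyranone and open the ring, or a nucleophile may add to the terminus of the newly formed conjugated alkyne.
- Fallback: the alkyne is installed by cross-coupling instead of homologation, setting out from 9.
- Heating with DMF dimethyl acetal gives (Z)-2-(benzyloxy)-3-(dimethylamino)-1-[2-(methoxymethoxy)-3,4,5,6-tetramethoxyphenyl]prop-2-en-1-one F5. Its geometry is of no consequence.
- HCl in MeOH removes the MOM group and closes this to 3-(benzyloxy)-5,6,7,8-tetramethoxy-4H-chromen-4-one F6.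
- The only pyranone C–H, at C2, is zincated with TMP2Zn·2MgCl2·2LiCl (TMP = 2,2,6,6-tetramethylpiperidide) and quenched with I2 to give 3-(benzyloxy)-2-iodo-5,6,7,8-tetramethoxy-4H-chromen-4-one F7.
- Sonogashira coupling with trimethylsilylacetylene (PdCl2(PPh3)2, CuI, Et3N) gives 3-(benzyloxy)-5,6,7,8-tetramethoxy-2-[(trimethylsilyl)ethynyl]-4H-chromen-4-one F8.
- Bu4NF buffered with AcOH removes silicon, and the route is rejoined at 14.

**Step 13.**
- Risk: demethylation may continue at C6 once the 5-oxygen is held in the boron chelate, cleavage at C5 may be incomplete, or the benzyl cation may transfer to the electron-rich ring B.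
- Fallback: the two deprotections are separated by mechanism, setting out from 23 and so also replacing step 12.
- Hydrogenation (H2, Pd/C, zerovalent palladium on carbon, EtOAc–MeOH) reduces the quinone and hydrogenolyses the benzyl ether in one operation, giving 2-(2,5-dihydroxyphenyl)-3-hydroxy-5,6,7,8-tetramethoxy-4H-chromen-4-one F9.
- Only the peri 5-OMe then remains to be cleaved, by chelation-controlled demethylation with AlCl3 in MeCN followed by dilute HCl, and the route is rejoined at 25.

## Further compounds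

F1 | step 10 | 2-(benzyloxy)-1-(2-hydroxy-3,4,5,6-tetramethoxyphenyl)ethan-1-one | Oc1c(OC)c(OC)c(OC)c(OC)c1C(=O)COCc1ccccc1
F2 | step 10 | 2-[(benzyloxy)acetyl]-3,4,5,6-tetramethoxyphenyl 2,5-bis(benzyloxy)benzoate | O=C(Oc1c(OC)c(OC)c(OC)c(OC)c1C(=O)COCc1ccccc1)c1cc(OCc2ccccc2)ccc1OCc1ccccc1
F3 | step 10 | 2-(benzyloxy)-1-[2,5-bis(benzyloxy)phenyl]-3-(2-hydroxy-3,4,5,6-tetramethoxyphenyl)propane-1,3-dione (racemic, enolisable) | O=C(c1cc(OCc2ccccc2)ccc1OCc1ccccc1)C(OCc1ccccc1)C(=O)c1c(O)c(OC)c(OC)c(OC)c1OC
F4 | step 10 | 3-(benzyloxy)-2-[2,5-bis(benzyloxy)phenyl]-5,6,7,8-tetramethoxy-4H-chromen-4-one | COc1c(OC)c(OC)c2c(=O)c(OCc3ccccc3)c(-c3cc(OCc4ccccc4)ccc3OCc3ccccc3)oc2c1OC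
F5 | step 8 | (Z)-2-(benzyloxy)-3-(dimethylamino)-1-[2-(methoxymethoxy)-3,4,5,6-tetramethoxyphenyl]prop-2-en-1-one | CN(C)/C=C(\OCc1ccccc1)C(=O)c1c(OCOC)c(OC)c(OC)c(OC)c1OC
F6 | step 8 | 3-(benzyloxy)-5,6,7,8-tetramethoxy-4H-chromen-4-one | COc1c(OC)c(OC)c2c(=O)c(OCc3ccccc3)coc2c1OC
F7 | step 8 | 3-(benzyloxy)-2-iodo-5,6,7,8-tetramethoxy-4H-chromen-4-one | COc1c(OC)c(OC)c2c(=O)c(OCc3ccccc3)c(I)oc2c1OC
F8 | step 8 | 3-(benzyloxy)-5,6,7,8-tetramethoxy-2-[(trimethylsilyl)ethynyl]-4H-chromen-4-one | COc1c(OC)c(OC)c2c(=O)c(OCc3ccccc3)c(C#C[Si](C)(C)C)oc2c1OC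
F9 | step 13 | 2-(2,5-dihydroxyphenyl)-3-hydroxy-5,6,7,8-tetramethoxy-4H-chromen-4-one | COc1c(OC)c(OC)c2c(=O)c(O)c(-c3cc(O)ccc3O)oc2c1OC
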